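## The problem

Superstolide A (55) is a 16-membered macrolactone (C1–C8, C17–C23 and the ring oxygen) laid across the C8–C17 bond of ring B of a cis-fused decalin (ring A: C9–C14; ring B: C8, C9, C14–C17). A (2E,4Z,6E)-trienoate ends at the quaternary C8 and an (18E,20E)-diene starts at C17, so both arms leave ring B from neighbouring carbons on the same face. Six stereocentres lie on the decalin (C8, C9, C11, C13, C14, C17) and five in the C22–C26 segment. The decalin centres can steer one another through the convex/concave bias of the cis fusion. The side-chain centres are too remote to be steered from the rings, so the two domains have to be made separately as single enantiomers and then joined. C8 is the hardest centre: quaternary, flanked by two sp2 arms and without a neighbouring heteroatom. Fragile features are: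
- the primary carbamate at C13 (base, hydride);
- the 4Z alkene of the trienoate (isomerisation on activation of the acid);
- the doubly allylic C17–H;
- the C13 oxygen, which is β to any carbonyl placed at C11 or C15 (elimination);
- the N-acetyl amino alcohol beside the lactone carbinol (acyl shift, hemiaminal formation once C23 is an aldehyde).

The enabling feature is that C8 is para to C15 in ring B while ring A is 1,3-dioxygenated at C11 and C13. Ring B therefore maps onto a 4,4-disubstituted cyclohexa-2,5-dienone with C15 as carbonyl, ring A onto a 1,3-dioxygenated butadiene, and the enone left after cycloaddition can pass configuration from C15 to C17.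

## Retrosynthesis

**Late functional groups.** No skeletal bond is cut in going from 55 to macrocycle 51. The N,O-acetal of 54 is opened last, the carbamate comes from alcohol 52, and 52 from silyl ether 51. O25 and N26 are tied in one N-acetyl oxazolidine, so O13 is the only free hydroxyl when the carbamate is made and the end game needs only fluoride, an isocyanate and a trace of acid.

**Ring closure at C5–C6.** Macrocycle 51 is opened at the C5–C6 single bond of the triene to give stannane/iodide 50, and the ester O–C1 of 50 is cut to give alcohol 48 and iodo-dienoic acid 45. Against lactonisation of a complete trienoic acid, this puts the acylation of the hindered C23 hydroxyl into an intermolecular step with a small acid used in excess. The 4Z-triene is then created only at ring closure, under neutral palladium catalysis with retention at both carbons. The forward step must close a 16-membered ring by sp2–sp2 coupling at high dilution.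

**C19–C20.** Stannane 48 comes from alkyne 47 and silyl alkyne 46, and 46 is cut at the diene single bond C19–C20 into alkenyl iodide 27 and alkenylboronate 39. This cut separates the two stereochemical domains exactly: 27 holds all six ring centres and 39 all five chain centres. It needs a coupling that tolerates a free hydroxyl and keeps both alkene geometries.

**C18=C19.** Iodide 27 is traced to methylalkyne 25, dibromoalkene 23, aldehyde 22 and alcohol 21. The trisubstituted E alkene is drawn from an alkyne by syn-hydrometalation because a stabilised-ylide olefination of 22 would need three further redox steps before coupling. The forward step must place the metal on C19, the less hindered alkyne carbon.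

**C17–C18.** Alcohol 21 is cut at C17–C18 to stannylmethyl ether 19 and allylic alcohol 18. A [2,3]-sigmatropic shift moves the substituent from O15 to C17 across one face and sets the C15=C16 alkene at the same time. The alternative, conjugate addition to the enone, would have to deliver carbon to the concave face beside a quaternary centre. The C15 carbinol must carry its oxygen on the alkynyl face.

**Oxidation-level adjustments.** Alcohol 18 comes from enone 17, methyl ether 17 from alcohol 16, 16 from diketone 15, and 15 from cycloadduct 14. C11 is reduced and methylated before C15 is touched, so the two carbinols never have to be told apart. No strong base is used while a carbonyl is β to O13.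

**Key disconnection.** Cycloadduct 14 is cut at C9–C10 and C13–C14 into dienone 9 and diene 13. Two achiral pieces replace a bicycle with four stereocentres, one of them quaternary. The forward reaction must choose one regiochemistry, the endo mode, the alkynyl face and one of two enantiotopic alkenes.

**Precursors of the key step.** Dienone 9 comes from silyl alkyne 8 by bis-allylic oxidation. Alkyne 8 comes from dibromoalkene 6, aldehyde 5, alcohol 4 and acid 3, and 3 from benzoic acid 1 by reductive methylation. Diene 13 comes from enone 12, enolate 11 and keto acetal 10.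

**Side chain.** Boronate 39 comes from alkene 38 by metathesis at C20. Alkene 38 is cut at C22–C23 to aldehyde 36, and the line runs back through oxazolidine 34, acetamide 33 and carbamate 31, which is cut at C24–C25 to aldehyde 29, made from amino alcohol 28. Two crotylborations each set two adjacent centres under reagent control matched with the substrate bias, and C26 is bought.

**Acid fragment.** Acid 45 comes from ester 44, cut at C2=C3 to alcohol 42, and 42 from iodoenoate 41 and ynoate 40. The 4Z geometry is fixed in the first step on a four-carbon molecule.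

## Roads not taken

**Alternative 1:** The cut is the C20–C21 bond inside the macrocycle. In the forward sense a seco-ester with two methyl-capped alkynes is closed by ring-closing alkyne metathesis with Mo(≡CC6H4OMe)(OSiPh3)3 and 5 Å molecular sieves to the macrocyclic 18-en-20-yne A1, and the triple bond is then reduced trans-selectively to the 20E alkene.
- Merits: alkyne metathesis ignores the seven alkenes, closes large rings reversibly, and uses no organotin at the ring-closing stage.
- Weak points: it is only an end game. It says nothing about how the cis-decalin with its six centres and two arms is made, so it would still need a construction such as the one chosen here. The complete (2E,4Z,6E)-trienoate must be in place before closure, so the hindered C23 hydroxyl is acylated with a full trienoic acid. Two further steps (trans-hydrometalation, protodemetalation) must then be run on a ring holding a conjugated triene and a diene.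
- Comparison: as a ring closure it is probably at least as reliable as the Stille closure chosen here, and cleaner in reagents. The chosen plan sets against it that the triene and diene emerge in their final form at the coupling steps, with no reduction after closure, and that the 4Z geometry is fixed in a four-carbon fragment.

**Alternative 2:** The cut is C13–C14, paired with re-formation of a C11–C16 bond in a bicyclo[2.2.2]octene cage. In the forward sense the potassium alkoxide of a C11 carbinol (KH, 18-crown-6) undergoes an anionic oxy-Cope shift that breaks C11–C16, forms C13–C14 and gives the cis-decalin C11 ketone A2.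
- Merits: the rearrangement is stereospecific, gives the cis fusion and the C11 ketone directly, and puts the C15=C16 alkene in place at once. That saves the reduction and allylic transfer that the chosen route spends on C15 and C17.
- Weak points: the cage substrate must already hold C8, C9, C16 and C17 in the right relative and absolute sense. At the quaternary C8 the competing groups would be methyl and a silyloxymethyl group, which differ little in size. The carbinol must be made by facial addition of an alkoxyvinyl metal. Both arms arrive as CH2O groups that need oxidation and olefination, one of them at a neopentyl position.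
- Comparison: it is better in that it avoids a β-oxygenated ketone at C15. The chosen plan sets against it that four centres and absolute configuration come in one step from two achiral partners, and that the C8 substituents (methyl against a linear alkyne) differ clearly in steric demand.

**Alternative 3:** The cut is in ring B. In the forward sense the second-generation Grubbs catalyst RuCl2(=CHPh)(H2IMes)(PCy3) engages a C14 vinyl group, opens a cyclobutene at its C7–C16 alkene and closes ring B, giving the cis-decalin A3 with the C15=C16 alkene and a vinyl group on C8.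
- Merits: strain release drives the step, the ring alkene lands in its final position, and no carbonyl is ever β to O13.
- Weak points: the substrate needs ring A with three centres plus a cyclobutene carrying the quaternary C8 and C17 in a fixed relation to them, and no element controls that relation. Ring-opening oligomerisation competes. The terminal vinyl group on a quaternary carbon is a poor handle for building the E-C6=C7 bond, because cross-metathesis at such a position is sluggish and a Heck reaction leaves the regiochemistry open.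
- Comparison: it is as good or better at placing the C15=C16 alkene. The chosen plan sets against it a C8 alkyne that becomes an E-alkenyl metal in one regiodefined step, and a ring construction in which every stereocentre has a named controlling element.

Key step: step 10

Remark: carbon labels C1–C27 are those of the macrolide in every intermediate; the (S)-antipode of the cycloaddition catalyst is assigned from the accepted carbonyl-binding model, and both antipodes are available.

## Route

Step 1
Reactants: 1 benzoic acid
Product: 3 1-methylcyclohexa-2,5-diene-1-carboxylic acid, via dilithium enediolate 2 (not isolated)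
Conditions: Li, NH3(l)/THF, −78 °C; MeI, −78 °C; NH4Cl, then aq. HCl
Reagents that add atoms: iodomethane, CI
Why: Birch reduction of the benzoate gives the cross-conjugated dianion, which is methylated at the carboxyl-bearing carbon (Birch reductive alkylation); no stereocentre is formed.

Step 2
Reactants: 3 1-methylcyclohexa-2,5-diene-1-carboxylic acid
Product: 4 (1-methylcyclohexa-2,5-dien-1-yl)methanol
Conditions: LiAlH4, THF, 0 °C → rt
Reagents that add atoms: none
Why: Hydride reduction of a carboxylic acid to the primary alcohol; the skipped diene is inert to LiAlH4.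

Step 3
Reactants: 4 (1-methylcyclohexa-2,5-dien-1-yl)methanol
Product: 5 1-methylcyclohexa-2,5-diene-1-carbaldehyde
Conditions: Dess–Martin periodinane, NaHCO3, CH2Cl2, 0 °C; carried on as a solution
Reagents that add atoms: none
Why: Dess–Martin oxidation of a primary alcohol; the aldehyde has no α-hydrogen and is not concentrated because it is volatile.

Step 4
Reactants: 5 1-methylcyclohexa-2,5-diene-1-carbaldehyde
Product: 6 3-(2,2-dibromoethenyl)-3-methylcyclohexa-1,4-diene
Conditions: CBr4, PPh3, CH2Cl2, 0 °C
Reagents that add atoms: tetrabromomethane, BrC(Br)(Br)Br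
Why: Corey–Fuchs dibromo-olefination (Wittig reaction of the ylide formed from CBr4 and PPh3), reliable for α-quaternary aldehydes.

Step 5
Reactants: 6 3-(2,2-dibromoethenyl)-3-methylcyclohexa-1,4-diene
Product: 8 trimethyl[(1-methylcyclohexa-2,5-dien-1-yl)ethynyl]silane, via lithium acetylide 7 (not isolated)
Conditions: n-BuLi (2.1 equiv), THF, −78 °C; TMSCl, −78 °C → rt
Reagents that add atoms: chlorotrimethylsilane, C[Si](C)(C)Cl
Why: Second stage of the Corey–Fuchs sequence (bromine–lithium exchange, Fritsch–Buttenberg–Wiechell rearrangement, deprotonation), followed by C-silylation of the acetylide.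

Step 6
Reactants: 8 trimethyl[(1-methylcyclohexa-2,5-dien-1-yl)ethynyl]silane
Product: 9 4-methyl-4-[(trimethylsilyl)ethynyl]cyclohexa-2,5-dien-1-one
Conditions: (C5H5NH)2Cr2O7, t-BuOOH, Celite, benzene, rt
Reagents that add atoms: tert-butyl hydroperoxide, CC(C)(C)OO
Why: Chromium-mediated peroxide oxidation of the doubly allylic CH2 of a Birch-type 1,4-diene to the cross-conjugated dienone (bis-allylic oxidation); the quaternary carbon blocks aromatisation.

Step 7
Reactants: 10 4,4-dimethoxybutan-2-one
Product: 11 sodium (E)-3-oxobut-1-en-1-olate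
Conditions: NaOH (1.0 equiv), H2O, rt → 40 °C; evaporation, azeotropic drying with toluene
Reagents that add atoms: sodium hydroxide, [Na+].[OH-]
Why: Base-induced β-elimination of methanol from the β-keto acetal, then addition–elimination of hydroxide on the vinylogous ester (vinylogous ester hydrolysis), gives the stabilised enolate of formylacetone.

Step 8
Reactants: 11 sodium (E)-3-oxobut-1-en-1-olate
Product: 12 (E)-4-[(tert-butyldimethylsilyl)oxy]but-3-en-2-one
Conditions: TBSCl, THF, 0 °C → rt
Reagents that add atoms: tert-butyl(chloro)dimethylsilane, CC(C)(C)[Si](C)(C)Cl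
Why: O-silylation of the enolate at the aldehyde-derived oxygen; the E vinylogous silyl ester is the thermodynamic isomer.

Step 9
Reactants: 12 (E)-4-[(tert-butyldimethylsilyl)oxy]but-3-en-2-one
Product: 13 (E)-1-[(tert-butyldimethylsilyl)oxy]-3-[(trimethylsilyl)oxy]buta-1,3-diene
Conditions: TMSOTf, Et3N, Et2O, 0 °C; filtration under argon, distillation
Reagents that add atoms: trimethylsilyl trifluoromethanesulfonate, C[Si](C)(C)OS(=O)(=O)C(F)(F)F
Why: Soft enolisation of the methyl ketone and O-silylation (silyl enol ether formation) gives the 2-silyloxy diene, as for the 1-methoxy analogue.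

Step 10
Reactants: 9 4-methyl-4-[(trimethylsilyl)ethynyl]cyclohexa-2,5-dien-1-one, 13 (E)-1-[(tert-butyldimethylsilyl)oxy]-3-[(trimethylsilyl)oxy]buta-1,3-diene
Product: 14 cis-fused cycloadduct (C11 silyl enol ether and C15 enone)
Conditions: (S)-3,3-diphenyl-1-(o-tolyl)tetrahydro-1H,3H-pyrrolo[1,2-c][1,3,2]oxazaborole·HNTf2 (20 mol%), 13 (1.5 equiv), CH2Cl2, −78 °C; Et3N quench; filtration through Et3N-treated silica
Reagents that add atoms: none
Why: The protonated oxazaborolidine binds the carbonyl oxygen and lowers the dienone LUMO, and the electron-rich diene adds in a concerted, asynchronous, normal-demand [4+2] cycloaddition in which the C9–C10 bond (CH2 terminus to the enone β-carbon) runs ahead of the C13–C14 bond; the closest known reactions are oxazaborolidinium-catalysed Diels–Alder additions of silyloxydienes to cyclic enones and quinone monoketals and Lewis-acid-promoted additions of 1-oxy-3-silyloxybutadienes to 4,4-disubstituted cyclohexadienones. Ring A closes as a six-membered carbocycle by suprafacial–suprafacial annulation onto the C9=C14 alkene, which fixes the cis fusion at C9 and C14. The diene approaches the face that carries the rod-like alkynyl group, which is smaller than methyl, so the C9–C10 bond is cis to the alkyne and C8 becomes stereogenic in the required sense. Endo orientation of the E-diene places the C13 silyloxy group cis to C15. Absolute configuration comes from the catalyst: bound to the carbonyl lone pair syn to an α-vinyl C–H, the (S)-catalyst screens one face of the adjacent alkene with an aryl group, and only for C9=C14 is the open face also the alkynyl face, whereas reaction at C16=C17 would force the diene past the methyl group. The step therefore needs regio-, endo-, facial and enantiotopic-alkene selectivity; the first two follow from the polarisation and geometry of the diene, the third from the size difference at C8 and the fourth from the agreement of catalyst and substrate bias. A second cycloaddition at the remaining enone is held back by the neighbouring quaternary carbon and by the limited excess of diene.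

Step 11
Reactants: 14 cis-fused cycloadduct
Product: 15 C11,C15-diketone
Conditions: 0.01 M HCl, THF–H2O (4:1), 0 °C, short contact
Reagents that add atoms: none
Why: Protodesilylation of the silyl enol ether unmasks the C11 ketone (silyl enol ether hydrolysis); dilute acid at 0 °C leaves the β-silyloxy group at C13 and the cis ring fusion untouched.

Step 12
Reactants: 15 C11,C15-diketone
Product: 16 C11 alcohol (11S)
Conditions: NaBH4, MeOH–CH2Cl2 (1:1), −78 °C
Reagents that add atoms: none
Why: At −78 °C borohydride reduces a saturated ketone faster than a conjugated, α-branched enone (chemoselective carbonyl reduction). Hydride enters C11 axially from the convex face (the face of H9 and H14), so the hydroxyl ends equatorial and cis to the C13 silyloxy group.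

Step 13
Reactants: 16 C11 alcohol
Product: 17 C11 methyl ether
Conditions: Me3OBF4, 1,8-bis(dimethylamino)naphthalene, CH2Cl2, 0 °C → rt
Reagents that add atoms: trimethyloxonium tetrafluoroborate, C[O+](C)C.F[B-](F)(F)F
Why: Meerwein O-methylation under non-basic conditions; a strong base is avoided because O13 is β to the C15 carbonyl and would be lost by E1cB elimination.

Step 14
Reactants: 17 C11 methyl ether
Product: 18 C15 allylic alcohol (15R)
Conditions: NaBH4, CeCl3·7H2O, MeOH, −78 °C
Reagents that add atoms: none
Why: Luche 1,2-reduction of the enone; the concave face of C15 is screened by ring A (C13 on C14 and the axial C10 on C9), so hydride adds from the convex face and the hydroxyl lies on the face of ring A and of the alkynyl group.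

Step 15
Reactants: 18 C15 allylic alcohol
Product: 19 C15 (tributylstannyl)methyl ether
Conditions: KH, 18-crown-6 (cat.), Bu3SnCH2I, THF, 0 °C → rt
Reagents that add atoms: tributyl(iodomethyl)stannane, CCCC[Sn](CCCC)(CCCC)CI
Why: Williamson etherification of the potassium alkoxide with a reactive primary iodide; the iodide is present from the start so that O-alkylation outruns a 1,3-silyl shift from O13.

Step 16
Reactants: 19 C15 (tributylstannyl)methyl ether
Product: 21 C17 hydroxymethyl decalin, via lithiomethyl ether 20 (not isolated)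
Conditions: n-BuLi, THF, −78 °C → −40 °C; aq. NH4Cl
Reagents that add atoms: none
Why: Tin–lithium exchange gives the α-alkoxy carbanion, which undergoes the [2,3]-Wittig–Still rearrangement through a five-membered envelope transition state. The shift is suprafacial, so the pseudoaxial C15–O bond on the alkynyl face is exchanged for a C17–C18 bond on the same face (trans to the C8 methyl) while the alkene moves to C15=C16.

Step 17
Reactants: 21 C17 hydroxymethyl decalin
Product: 22 C18 aldehyde
Conditions: Dess–Martin periodinane, NaHCO3, CH2Cl2, 0 °C; used at once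
Reagents that add atoms: none
Why: Buffered Dess–Martin oxidation; neutral conditions keep the β,γ-unsaturated aldehyde from epimerising at C17 or moving into conjugation.

Step 18
Reactants: 22 C18 aldehyde
Product: 23 1,1-dibromoalkene
Conditions: CBr4, PPh3, Et3N, CH2Cl2, −20 °C → 0 °C
Reagents that add atoms: tetrabromomethane, BrC(Br)(Br)Br
Why: Corey–Fuchs dibromo-olefination; the amine buffer protects the C17 stereocentre and the silyl ether from adventitious HBr.

Step 19
Reactants: 23 1,1-dibromoalkene
Product: 25 C18–C19 methylalkyne, via lithium acetylide 24 (not isolated)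
Conditions: n-BuLi (2.2 equiv), THF, −78 °C; MeI, DMPU, −78 °C → rt
Reagents that add atoms: iodomethane, CI
Why: Corey–Fuchs alkyne formation and C-methylation of the acetylide in one flask; the silyl-capped C6–C7 alkyne has no acidic proton and stays distinct from the new alkyne.

Step 20
Reactants: 25 C18–C19 methylalkyne
Product: 27 (E)-C19 alkenyl iodide, via alkenylzirconocene chloride 26 (not isolated)
Conditions: Cp2Zr(H)Cl (2.0 equiv), THF, rt → 40 °C; I2, 0 °C
Reagents that add atoms: iodine, II
Why: syn-Hydrozirconation of the internal alkyne; with excess hydride the regioisomers equilibrate to the one with zirconium on the methyl-bearing C19, away from the branched C17, and iodinolysis with retention gives the E iodoalkene. The silyl alkyne on the quaternary carbon and the ring alkene are too hindered to compete.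

Step 21
Reactants: 28 tert-butyl N-[(2R)-1-hydroxypropan-2-yl]carbamate (N-Boc-D-alaninol)
Product: 29 tert-butyl N-[(2R)-1-oxopropan-2-yl]carbamate
Conditions: Dess–Martin periodinane, water-saturated CH2Cl2, rt; used at once
Reagents that add atoms: none
Why: Dess–Martin oxidation gives the N-Boc α-amino aldehyde, whose configuration holds when it is used directly.

Step 22
Reactants: 29 tert-butyl N-[(2R)-1-oxopropan-2-yl]carbamate
Product: 31 anti,anti homoallylic alcohol, via borinate 30 (not isolated)
Conditions: (E)-crotyl-B(Ipc)2 [made at −78 °C from trans-2-butene, n-BuLi, KOt-Bu, (−)-Ipc2BOMe (from (+)-α-pinene) and BF3·OEt2], THF, −78 °C; then NaOH, H2O2, 0 °C → rt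
Reagents that add atoms: (E)-but-2-enylbis(isopinocampheyl)borane of the (+)-α-pinene series, C/C=C/CB([C@@H]1C[C@@H]2C[C@H]([C@H]1C)C2(C)C)[C@@H]1C[C@@H]2C[C@H]([C@H]1C)C2(C)C
Why: Brown crotylboration through a chair Zimmerman–Traxler transition state: the E-crotyl geometry gives the 24,25-anti relation, and the isopinocampheyl groups direct attack to the Si face of the aldehyde, which the Felkin–Anh preference of the α-carbamate reinforces, giving the 25,26-anti amino alcohol.

Step 23
Reactants: 31 anti,anti homoallylic alcohol
Product: 33 N-acetyl amino alcohol, via ammonium trifluoroacetate 32 (not isolated)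
Conditions: TFA, CH2Cl2, 0 °C; evaporation; Ac2O (1.1 equiv), Et3N, MeOH, 0 °C
Reagents that add atoms: acetic anhydride, CC(=O)OC(C)=O
Why: Acidolysis of the Boc group, then chemoselective N-acetylation of the amine in methanol, where the secondary alcohol is not acylated.

Step 24
Reactants: 33 N-acetyl amino alcohol
Product: 34 N-acetyl-2,2-dimethyloxazolidine
Conditions: 2-methoxypropene, pyridinium p-toluenesulfonate (cat.), toluene, 60 °C
Reagents that add atoms: 2-methoxypropene, COC(C)=C
Why: Acid-catalysed N,O-acetalisation of an N-acyl amino alcohol; it removes the amide N–H and masks O25 in one operation, so the later C23 aldehyde cannot close to a cyclic hemiaminal.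

Step 25
Reactants: 34 N-acetyl-2,2-dimethyloxazolidine
Product: 36 C23 aldehyde, via ozonide 35 (not isolated)
Conditions: O3, CH2Cl2, −78 °C; PPh3, −78 °C → rt; used at once
Reagents that add atoms: ozone, [O-][O+]=O
Why: Ozonolysis with reductive work-up; the α-methyl aldehyde is used crude to avoid epimerisation at C24.

Step 26
Reactants: 36 C23 aldehyde
Product: 38 C20–C27 homoallylic alcohol, via borinate 37 (not isolated)
Conditions: (E)-crotyl-B(Ipc)2 [made at −78 °C from trans-2-butene, n-BuLi, KOt-Bu, (+)-Ipc2BOMe (from (−)-α-pinene) and BF3·OEt2], THF, −78 °C; then NaOH, H2O2, 0 °C → rt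
Reagents that add atoms: (E)-but-2-enylbis(isopinocampheyl)borane of the (−)-α-pinene series, C/C=C/CB([C@H]1C[C@H]2C[C@@H]([C@@H]1C)C2(C)C)[C@H]1C[C@H]2C[C@@H]([C@@H]1C)C2(C)C
Why: Second Brown crotylboration: the E-crotyl geometry sets the 22,23-anti relation, and this reagent antipode attacks the Re face, which is also the Felkin–Anh face of the α-methyl aldehyde (matched pairing), giving the 23,24-syn relation.

Step 27
Reactants: 38 C20–C27 homoallylic alcohol
Product: 39 (E)-C20 alkenylboronate
Conditions: vinylboronic acid pinacol ester (3 equiv), second-generation Hoveyda–Grubbs catalyst RuCl2(H2IMes)(=CH-C6H4-2-O-i-Pr) (5 mol%), CH2Cl2, 40 °C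
Reagents that add atoms: 2-ethenyl-4,4,5,5-tetramethyl-1,3,2-dioxaborolane, C=CB1OC(C)(C)C(C)(C)O1
Why: Olefin cross-metathesis of a terminal alkene with a vinylboronate; the bulky boronate and the allylic branch favour the E alkenylboronate, and loss of ethene drives the reaction.

Step 28
Reactants: 40 ethyl but-2-ynoate
Product: 41 ethyl (2Z)-3-iodobut-2-enoate
Conditions: NaI, AcOH, 115 °C
Reagents that add atoms: sodium iodide, [Na+].[I-]
Why: Conjugate hydroiodination of the ynoate; anti addition of iodide and proton gives the Z β-iodoenoate.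

Step 29
Reactants: 41 ethyl (2Z)-3-iodobut-2-enoate
Product: 42 (2Z)-3-iodobut-2-en-1-ol
Conditions: i-Bu2AlH, CH2Cl2, −78 °C → 0 °C; aq. KNaC4H4O6 work-up
Reagents that add atoms: none
Why: 1,2-Reduction of the enoate to the allylic alcohol by the aluminium hydride; the alkene geometry is untouched.

Step 30
Reactants: 42 (2Z)-3-iodobut-2-en-1-ol
Product: 44 ethyl (2E,4Z)-5-iodohexa-2,4-dienoate, via (2Z)-3-iodobut-2-enal 43 (not isolated)
Conditions: MnO2, Ph3P=CHCO2Et, CH2Cl2, rt
Reagents that add atoms: ethyl (triphenylphosphoranylidene)acetate, CCOC(=O)C=P(c1ccccc1)(c1ccccc1)c1ccccc1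
Why: Tandem allylic oxidation–Wittig olefination: the sensitive Z iodoenal is trapped as it forms by the stabilised ylide, which makes the new C2=C3 alkene E.

Step 31
Reactants: 44 ethyl (2E,4Z)-5-iodohexa-2,4-dienoate
Product: 45 (2E,4Z)-5-iodohexa-2,4-dienoic acid
Conditions: LiOH, THF–MeOH–H2O, 0 °C → rt; aq. HCl to pH 3
Reagents that add atoms: lithium hydroxide, [Li+].[OH-]
Why: Saponification of the ethyl ester; the alkenyl iodide and both alkene geometries are stable to cold hydroxide.

Step 32
Reactants: 27 (E)-C19 alkenyl iodide, 39 (E)-C20 alkenylboronate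
Product: 46 C6–C27 dienyl alcohol
Conditions: Pd(dppf)Cl2·CH2Cl2 (10 mol%), K3PO4 (3 M aq.), THF–DMF, rt
Reagents that add atoms: none
Why: Suzuki–Miyaura coupling of an alkenyl iodide with an alkenylboronate proceeds with retention at both carbons and gives the (18E,20E)-diene; the free C23 hydroxyl, the silyl alkyne and the N,O-acetal are tolerated.

Step 33
Reactants: 46 C6–C27 dienyl alcohol
Product: 47 terminal C6–C7 alkyne
Conditions: K2CO3 (cat.), MeOH, rt
Reagents that add atoms: none
Why: Methanolysis of the alkynyl C–Si bond; the secondary silyl ether and the N-acetyl oxazolidine are stable to carbonate in methanol.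

Step 34
Reactants: 47 terminal C6–C7 alkyne
Product: 48 (E)-C6 alkenylstannane
Conditions: Bu3SnH, PdCl2(PPh3)2 (5 mol%), THF, 0 °C
Reagents that add atoms: tributylstannane, CCCC[SnH](CCCC)CCCC
Why: Palladium-catalysed syn-hydrostannation of a terminal alkyne; the quaternary C8 forces tin onto the terminal carbon C6 and gives the E alkenylstannane, and the alkyne reacts well ahead of the diene.

Step 35
Reactants: 45 (2E,4Z)-5-iodohexa-2,4-dienoic acid, 48 (E)-C6 alkenylstannane
Product: 50 C23 iodo-dienoate ester, via mixed anhydride 49 (not isolated)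
Conditions: 45 (3 equiv), 2,4,6-trichlorobenzoyl chloride, Et3N, THF, rt; then 48, DMAP, toluene, rt
Reagents that add atoms: none
Why: Yamaguchi esterification through the mixed anhydride; the hindered C23 hydroxyl is the only free OH and is acylated intermolecularly with an excess of the small acid.

Step 36
Reactants: 50 C23 iodo-dienoate ester
Product: 51 protected macrolactone
Conditions: Pd2(dba)3 (20 mol%), AsPh3, DMF, 0.5 mM, rt
Reagents that add atoms: none
Why: Intramolecular Stille coupling of the C5 alkenyl iodide with the C6 alkenylstannane under zerovalent palladium; both carbons react with retention, so the 4Z and 6E geometries pass into the triene as the 16-membered ring closes at high dilution.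

Step 37
Reactants: 51 protected macrolactone
Product: 52 C13 alcohol
Conditions: HF·pyridine, pyridine, THF, 0 °C → rt
Reagents that add atoms: none
Why: Fluoride cleavage of the only silyl ether (desilylation); the pyridine buffer protects the N,O-acetal and the polyene.

Step 38
Reactants: 52 C13 alcohol
Product: 54 C13 carbamate, via N-trichloroacetyl carbamate 53 (not isolated)
Conditions: Cl3CC(O)NCO, CH2Cl2, 0 °C; then neutral Al2O3, rt
Reagents that add atoms: trichloroacetyl isocyanate, O=C=NC(=O)C(Cl)(Cl)Cl
Why: Carbamoylation of the only free hydroxyl with an acyl isocyanate and hydrolytic removal of the trichloroacetyl group on neutral alumina; no base strong enough to open the lactone is used.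

Step 39
Reactants: 54 C13 carbamate
Product: 55 superstolide A
Conditions: p-TsOH·H2O (cat.), MeOH, 0 °C → rt
Reagents that add atoms: none
Why: Acid-catalysed methanolysis of the N,O-isopropylidene acetal (transacetalisation) frees the C25 hydroxyl and the acetamide N–H in one step under conditions that the carbamate, the lactone and the polyene withstand.

## Compound list

1 | benzoic acid | OC(=O)c1ccccc1 | starting material
2 | dilithium (cyclohexa-2,5-dien-1-ylidene)methanediolate | [Li+].[Li+].[O-]C([O-])=C1C=CCC=C1 | intermediate (not isolated)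
3 | 1-methylcyclohexa-2,5-diene-1-carboxylic acid | CC1(C(=O)O)C=CCC=C1 | intermediate
4 | (1-methylcyclohexa-2,5-dien-1-yl)methanol | CC1(CO)C=CCC=C1 | intermediate
5 | 1-methylcyclohexa-2,5-diene-1-carbaldehyde | CC1(C=O)C=CCC=C1 | intermediate
6 | 3-(2,2-dibromoethenyl)-3-methylcyclohexa-1,4-diene | CC1(C=C(Br)Br)C=CCC=C1 | intermediate
7 | lithium (1-methylcyclohexa-2,5-dien-1-yl)acetylide | [Li]C#CC1(C)C=CCC=C1 | intermediate (not isolated)
8 | trimethyl[(1-methylcyclohexa-2,5-dien-1-yl)ethynyl]silane | CC1(C#C[Si](C)(C)C)C=CCC=C1 | intermediate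
9 | 4-methyl-4-[(trimethylsilyl)ethynyl]cyclohexa-2,5-dien-1-one | CC1(C#C[Si](C)(C)C)C=CC(=O)C=C1 | intermediate
10 | 4,4-dimethoxybutan-2-one | CC(=O)CC(OC)OC | starting material
11 | sodium (E)-3-oxobut-1-en-1-olate | CC(=O)/C=C/[O-].[Na+] | intermediate
12 | (E)-4-[(tert-butyldimethylsilyl)oxy]but-3-en-2-one | CC(=O)/C=C/O[Si](C)(C)C(C)(C)C | intermediate
13 | (E)-1-[(tert-butyldimethylsilyl)oxy]-3-[(trimethylsilyl)oxy]buta-1,3-diene | C=C(O[Si](C)(C)C)/C=C/O[Si](C)(C)C(C)(C)C | intermediate
14 | (4S,4aR,8S,8aR)-8-[(tert-butyldimethylsilyl)oxy]-4-methyl-6-[(trimethylsilyl)oxy]-4-[(trimethylsilyl)ethynyl]-4a,5,8,8a-tetrahydronaphthalen-1(4H)-one; cis-fused cycloadduct (macrolide labels: C15 ketone, C16=C17, C11=C12 silyl enol ether; alkynyl group, C10 and O13 on one face, C8 methyl, H9 and H14 on the other) | C[Si](C)(C)OC1=C[C@H](O[Si](C)(C)C(C)(C)C)[C@@H]2C(=O)C=C[C@](C)(C#C[Si](C)(C)C)[C@@H]2C1 | intermediate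
15 | (4S,4aR,8S,8aR)-8-[(tert-butyldimethylsilyl)oxy]-4-methyl-4-[(trimethylsilyl)ethynyl]-4a,5,8,8a-tetrahydronaphthalene-1,6(4H,7H)-dione (C11,C15-diketone) | O=C1C[C@H](O[Si](C)(C)C(C)(C)C)[C@@H]2C(=O)C=C[C@](C)(C#C[Si](C)(C)C)[C@@H]2C1 | intermediate
16 | C11 alcohol: 15 with C11=O reduced to the (11S)-carbinol, OH cis to the C13 silyloxy group and trans to H9/H14 | O[C@@H]1C[C@H](O[Si](C)(C)C(C)(C)C)[C@@H]2C(=O)C=C[C@](C)(C#C[Si](C)(C)C)[C@@H]2C1 | intermediate
17 | C11 methyl ether of 16 (11-OMe, 13-OTBS, C15 enone, 8-methyl, 8-trimethylsilylethynyl) | CO[C@@H]1C[C@H](O[Si](C)(C)C(C)(C)C)[C@@H]2C(=O)C=C[C@](C)(C#C[Si](C)(C)C)[C@@H]2C1 | intermediate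
18 | C15 allylic alcohol: 17 with C15=O reduced to the (15R)-carbinol, OH on the face of the alkynyl group and of C13, trans to H14 | CO[C@@H]1C[C@H](O[Si](C)(C)C(C)(C)C)[C@@H]2[C@H](O)C=C[C@](C)(C#C[Si](C)(C)C)[C@@H]2C1 | intermediate
19 | C15 O-[(tributylstannyl)methyl] ether of 18 | CO[C@@H]1C[C@H](O[Si](C)(C)C(C)(C)C)[C@@H]2[C@H](OC[Sn](CCCC)(CCCC)CCCC)C=C[C@](C)(C#C[Si](C)(C)C)[C@@H]2C1 | intermediate
20 | C15 O-(lithiomethyl) ether of 18 | CO[C@@H]1C[C@H](O[Si](C)(C)C(C)(C)C)[C@@H]2[C@H](OC[Li])C=C[C@](C)(C#C[Si](C)(C)C)[C@@H]2C1 | intermediate (not isolated)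
21 | C17 hydroxymethyl cis-decalin: C15=C16 alkene, C17–CH2OH cis to the C8 alkynyl group and trans to the C8 methyl; 11-OMe, 13-OTBS | CO[C@@H]1C[C@H](O[Si](C)(C)C(C)(C)C)[C@@H]2C=C[C@H](CO)[C@](C)(C#C[Si](C)(C)C)[C@@H]2C1 | intermediate
22 | C18 aldehyde of 21 | CO[C@@H]1C[C@H](O[Si](C)(C)C(C)(C)C)[C@@H]2C=C[C@H](C=O)[C@](C)(C#C[Si](C)(C)C)[C@@H]2C1 | intermediate
23 | 1,1-dibromoalkene (C17–CH=CBr2) | CO[C@@H]1C[C@H](O[Si](C)(C)C(C)(C)C)[C@@H]2C=C[C@H](C=C(Br)Br)[C@](C)(C#C[Si](C)(C)C)[C@@H]2C1 | intermediate
24 | lithium acetylide (C17–C≡C–Li) | CO[C@@H]1C[C@H](O[Si](C)(C)C(C)(C)C)[C@@H]2C=C[C@H](C#C[Li])[C@](C)(C#C[Si](C)(C)C)[C@@H]2C1 | intermediate (not isolated)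
25 | methylalkyne (C17–C≡C–CH3) | CO[C@@H]1C[C@H](O[Si](C)(C)C(C)(C)C)[C@@H]2C=C[C@H](C#CC)[C@](C)(C#C[Si](C)(C)C)[C@@H]2C1 | intermediate
26 | (E)-alkenylzirconocene chloride (C17–CH=C(CH3)–ZrCp2Cl, Zr trans to C17) | CO[C@@H]1C[C@H](O[Si](C)(C)C(C)(C)C)[C@@H]2C=C[C@H](/C=C(C)/[Zr](Cl)(C3C=CC=C3)C3C=CC=C3)[C@](C)(C#C[Si](C)(C)C)[C@@H]2C1 | intermediate (not isolated)
27 | (E)-alkenyl iodide (C17–CH=C(CH3)–I, iodine trans to C17) | CO[C@@H]1C[C@H](O[Si](C)(C)C(C)(C)C)[C@@H]2C=C[C@H](/C=C(C)/I)[C@](C)(C#C[Si](C)(C)C)[C@@H]2C1 | intermediate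
28 | tert-butyl N-[(2R)-1-hydroxypropan-2-yl]carbamate (N-Boc-D-alaninol) | C[C@@H](NC(=O)OC(C)(C)C)CO | starting material
29 | tert-butyl N-[(2R)-1-oxopropan-2-yl]carbamate | C[C@@H](NC(=O)OC(C)(C)C)C=O | intermediate
30 | bis(isopinocampheyl)borinate of 31 | C=C[C@H](C)[C@H](OB([C@@H]1C[C@@H]2C[C@H]([C@H]1C)C2(C)C)[C@@H]1C[C@@H]2C[C@H]([C@H]1C)C2(C)C)[C@@H](C)NC(=O)OC(C)(C)C | intermediate (not isolated)
31 | tert-butyl N-[(2R,3S,4S)-3-hydroxy-4-methylhex-5-en-2-yl]carbamate | C=C[C@H](C)[C@H](O)[C@@H](C)NC(=O)OC(C)(C)C | intermediate
32 | (2R,3S,4S)-3-hydroxy-4-methylhex-5-en-2-aminium trifluoroacetate | C=C[C@H](C)[C@H](O)[C@@H](C)[NH3+].[O-]C(=O)C(F)(F)F | intermediate (not isolated)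
33 | N-[(2R,3S,4S)-3-hydroxy-4-methylhex-5-en-2-yl]acetamide | C=C[C@H](C)[C@H](O)[C@@H](C)NC(C)=O | intermediate
34 | 1-[(4R,5S)-5-[(2S)-but-3-en-2-yl]-2,2,4-trimethyl-1,3-oxazolidin-3-yl]ethan-1-one | C=C[C@H](C)[C@@H]1OC(C)(C)N(C(C)=O)[C@@H]1C | intermediate
35 | 1,2,4-trioxolane (ozonide) of 34 | O1OC(OC1)[C@H](C)[C@@H]2OC(C)(C)N(C(C)=O)[C@@H]2C | intermediate (not isolated)
36 | (2R)-2-[(4R,5S)-3-acetyl-2,2,4-trimethyl-1,3-oxazolidin-5-yl]propanal | O=C[C@H](C)[C@@H]1OC(C)(C)N(C(C)=O)[C@@H]1C | intermediate
37 | bis(isopinocampheyl)borinate of 38 | C=C[C@@H](C)[C@@H](OB([C@H]2C[C@H]3C[C@@H]([C@@H]2C)C3(C)C)[C@H]2C[C@H]3C[C@@H]([C@@H]2C)C3(C)C)[C@H](C)[C@@H]1OC(C)(C)N(C(C)=O)[C@@H]1C | intermediate (not isolated)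
38 | 1-[(4R,5S)-5-[(2S,3R,4R)-3-hydroxy-4-methylhex-5-en-2-yl]-2,2,4-trimethyl-1,3-oxazolidin-3-yl]ethan-1-one | C=C[C@@H](C)[C@@H](O)[C@H](C)[C@@H]1OC(C)(C)N(C(C)=O)[C@@H]1C | intermediate
39 | 1-[(4R,5S)-5-[(2S,3R,4R,5E)-3-hydroxy-4-methyl-6-(4,4,5,5-tetramethyl-1,3,2-dioxaborolan-2-yl)hex-5-en-2-yl]-2,2,4-trimethyl-1,3-oxazolidin-3-yl]ethan-1-one | CC1(C)OB(/C=C/[C@@H](C)[C@@H](O)[C@H](C)[C@@H]2OC(C)(C)N(C(C)=O)[C@@H]2C)OC1(C)C | intermediate
40 | ethyl but-2-ynoate | CCOC(=O)C#CC | starting material
41 | ethyl (2Z)-3-iodobut-2-enoate | C/C(I)=C/C(=O)OCC | intermediate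
42 | (2Z)-3-iodobut-2-en-1-ol | C/C(I)=C/CO | intermediate
43 | (2Z)-3-iodobut-2-enal | C/C(I)=C/C=O | intermediate (not isolated)
44 | ethyl (2E,4Z)-5-iodohexa-2,4-dienoate | CCOC(=O)/C=C/C=C(C)\I | intermediate
45 | (2E,4Z)-5-iodohexa-2,4-dienoic acid | OC(=O)/C=C/C=C(C)\I | intermediate
46 | C6–C27 dienyl alcohol: decalin of 27 joined at C19 to C20 of the side chain as the (18E,20E)-diene; free 23-OH, O25/N26 as N-acetyl-2,2-dimethyloxazolidine, C6–C7 alkyne silyl-capped | CO[C@@H]1C[C@H](O[Si](C)(C)C(C)(C)C)[C@@H]2C=C[C@H](/C=C(C)/C=C/[C@@H](C)[C@@H](O)[C@H](C)[C@@H]3OC(C)(C)N(C(C)=O)[C@@H]3C)[C@](C)(C#C[Si](C)(C)C)[C@@H]2C1 | intermediate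
47 | terminal alkyne: 46 without the alkynyl silyl group | CO[C@@H]1C[C@H](O[Si](C)(C)C(C)(C)C)[C@@H]2C=C[C@H](/C=C(C)/C=C/[C@@H](C)[C@@H](O)[C@H](C)[C@@H]3OC(C)(C)N(C(C)=O)[C@@H]3C)[C@](C)(C#C)[C@@H]2C1 | intermediate
48 | (6E)-alkenylstannane: C8–CH=CH–SnBu3 in place of the alkyne of 47 | CO[C@@H]1C[C@H](O[Si](C)(C)C(C)(C)C)[C@@H]2C=C[C@H](/C=C(C)/C=C/[C@@H](C)[C@@H](O)[C@H](C)[C@@H]3OC(C)(C)N(C(C)=O)[C@@H]3C)[C@](C)(/C=C/[Sn](CCCC)(CCCC)CCCC)[C@@H]2C1 | intermediate
49 | (2E,4Z)-5-iodohexa-2,4-dienoic 2,4,6-trichlorobenzoic anhydride | O=C(OC(=O)/C=C/C=C(C)\I)c1c(Cl)cc(Cl)cc1Cl | intermediate (not isolated)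
50 | C23 (2E,4Z)-5-iodohexa-2,4-dienoate ester of 48 | CO[C@@H]1C[C@H](O[Si](C)(C)C(C)(C)C)[C@@H]2C=C[C@H](/C=C(C)/C=C/[C@@H](C)[C@@H](OC(=O)/C=C/C=C(C)\I)[C@H](C)[C@@H]3OC(C)(C)N(C(C)=O)[C@@H]3C)[C@](C)(/C=C/[Sn](CCCC)(CCCC)CCCC)[C@@H]2C1 | intermediate
51 | protected macrolactone: superstolide A skeleton with 13-OTBS and O25/N26 as N-acetyl-2,2-dimethyloxazolidine | CO[C@@H]1C[C@H](O[Si](C)(C)C(C)(C)C)[C@@H]2C=C[C@@H]3/C=C(C)/C=C/[C@@H](C)[C@H]([C@H](C)[C@@H]4OC(C)(C)N(C(C)=O)[C@@H]4C)OC(=O)/C=C/C=C(C)\C=C\[C@]3(C)[C@@H]2C1 | intermediate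
52 | C13 alcohol of 51 | CO[C@@H]1C[C@H](O)[C@@H]2C=C[C@@H]3/C=C(C)/C=C/[C@@H](C)[C@H]([C@H](C)[C@@H]4OC(C)(C)N(C(C)=O)[C@@H]4C)OC(=O)/C=C/C=C(C)\C=C\[C@]3(C)[C@@H]2C1 | intermediate
53 | C13 N-(trichloroacetyl)carbamate of 52 | CO[C@@H]1C[C@H](OC(=O)NC(=O)C(Cl)(Cl)Cl)[C@@H]2C=C[C@@H]3/C=C(C)/C=C/[C@@H](C)[C@H]([C@H](C)[C@@H]4OC(C)(C)N(C(C)=O)[C@@H]4C)OC(=O)/C=C/C=C(C)\C=C\[C@]3(C)[C@@H]2C1 | intermediate (not isolated)
54 | C13 carbamate with O25/N26 still as N-acetyl-2,2-dimethyloxazolidine | CO[C@@H]1C[C@H](OC(N)=O)[C@@H]2C=C[C@@H]3/C=C(C)/C=C/[C@@H](C)[C@H]([C@H](C)[C@@H]4OC(C)(C)N(C(C)=O)[C@@H]4C)OC(=O)/C=C/C=C(C)\C=C\[C@]3(C)[C@@H]2C1 | intermediate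
55 | superstolide A | CO[C@@H]1C[C@H](OC(N)=O)[C@@H]2C=C[C@@H]3/C=C(C)/C=C/[C@@H](C)[C@H]([C@H](C)[C@H](O)[C@@H](C)NC(C)=O)OC(=O)/C=C/C=C(C)\C=C\[C@]3(C)[C@@H]2C1 | target

## Step count and least certain steps

Total number of steps: 39. Longest linear sequence: 25 steps (steps 1–6, 10–20 and 32–39).

**Step 10 (key step).** The most likely failure is weak discrimination between the two enantiotopic alkenes, so some of the mirror-image adduct may form and the enantiomeric purity would fall. A second hazard is protodesilylation of the diene by the acidic catalyst, which would divert material to an open-chain Mukaiyama–Michael product. If the sense of induction is opposite to the model, the (R)-catalyst is used instead. Fallback by resolution in place of asymmetric catalysis: 9 and 13 are combined under an achiral Lewis acid (Et2AlCl, CH2Cl2, −78 °C), which gives 14 together with the mirror-image cycloadduct F1. Hydrolysis as in step 11 gives 15 together with the mirror-image diketone F2, and the two are separated by preparative chromatography on a chiral stationary phase. The route is rejoined at 15.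

**Step 12.** Hydride may also attack the C15 enone, or the borohydride medium may trigger elimination of the C13 silyloxy group, because both carbonyls are present and O13 is β to each. Fallback: 15 is reduced at both carbonyls under Luche conditions (NaBH4, CeCl3·7H2O, MeOH, −78 °C) to the C11,C15-diol F3. The unhindered equatorial C11 hydroxyl is then methylated selectively (Me3OBF4, 1,8-bis(dimethylamino)naphthalene, CH2Cl2, low temperature) in the presence of the hindered pseudoaxial C15 hydroxyl. The route is rejoined at 18.

**Step 16 (with step 15).** The carbanion may undergo a [1,2]-shift or simple protonation, because C17 lies next to the quaternary C8. In step 15 the alkoxide may also trigger a 1,3-shift of the silyl group from O13 to O15. Fallback by a [3,3] shift that needs no alkoxide: 18 is heated with triethyl orthoacetate and a trace of propionic acid (xylene, 140 °C, Johnson–Claisen rearrangement, also suprafacial) to give the C17 acetic ester F4. Its enolate (KN(SiMe3)2, THF, −78 °C) is hydroxylated with 2-(phenylsulfonyl)-3-phenyloxaziridine to the α-hydroxy ester F5. LiAlH4 gives the 1,2-diol F6, and NaIO4 cleaves it to aldehyde 22, where the route is rejoined.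

**Step 20.** Zirconium may add with the wrong regiochemistry (onto C18), or the hydride may attack the silyl alkyne or the ring alkene during the equilibration with excess reagent. Fallback from the dibromoalkene: 23 is coupled with 39 at the bromine trans to C17 (Pd(PPh3)4, aq. K3PO4, THF; the less hindered C–Br bond of a 1,1-dibromoalkene reacts first) to give the (18Z)-19-bromodiene F7. The remaining bromine is replaced by methyl with retention (Me2Zn, Pd(t-Bu3P)2, THF), which gives 46, where the route is rejoined.

**Step 36.** Intermolecular coupling (oligomers), protodestannylation at the slow, dilute stage, or palladium-induced isomerisation of the 4Z alkene may compete with ring closure. Fallback by closing the ring at the ester instead: 48 is coupled intermolecularly with ester 44 (Pd2(dba)3, AsPh3, DMF) to the triene ethyl ester F8. Saponification (LiOH, THF–H2O) gives the seco acid F9, and Yamaguchi macrolactonisation (2,4,6-trichlorobenzoyl chloride, Et3N, then DMAP, toluene, high dilution) onto the C23 hydroxyl gives 51, where the route is rejoined.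

Further compounds
F1 | step 10 | mirror-image cycloadduct (enantiomer of 14) | C[Si](C)(C)OC1=C[C@@H](O[Si](C)(C)C(C)(C)C)[C@H]2C(=O)C=C[C@@](C)(C#C[Si](C)(C)C)[C@H]2C1
F2 | step 10 | mirror-image diketone (enantiomer of 15) | O=C1C[C@@H](O[Si](C)(C)C(C)(C)C)[C@H]2C(=O)C=C[C@@](C)(C#C[Si](C)(C)C)[C@H]2C1
F3 | step 12 | C11,C15-diol (both hydroxyls on the face of the alkynyl group, 13-OTBS) | O[C@@H]1C[C@H](O[Si](C)(C)C(C)(C)C)[C@@H]2[C@H](O)C=C[C@](C)(C#C[Si](C)(C)C)[C@@H]2C1
F4 | step 16 | C17 ethoxycarbonylmethyl decalin (C17–CH2CO2Et, C15=C16) | CO[C@@H]1C[C@H](O[Si](C)(C)C(C)(C)C)[C@@H]2C=C[C@H](CC(=O)OCC)[C@](C)(C#C[Si](C)(C)C)[C@@H]2C1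
F5 | step 16 | α-hydroxy ester (C17–CH(OH)CO2Et, carbinol configuration not controlled) | CO[C@@H]1C[C@H](O[Si](C)(C)C(C)(C)C)[C@@H]2C=C[C@H](C(O)C(=O)OCC)[C@](C)(C#C[Si](C)(C)C)[C@@H]2C1
F6 | step 16 | 1,2-diol (C17–CH(OH)CH2OH) | CO[C@@H]1C[C@H](O[Si](C)(C)C(C)(C)C)[C@@H]2C=C[C@H](C(O)CO)[C@](C)(C#C[Si](C)(C)C)[C@@H]2C1
F7 | step 20 | (18Z,20E)-19-bromodiene (46 with bromine in place of the C19 methyl) | CO[C@@H]1C[C@H](O[Si](C)(C)C(C)(C)C)[C@@H]2C=C[C@H](/C=C(Br)/C=C/[C@@H](C)[C@@H](O)[C@H](C)[C@@H]3OC(C)(C)N(C(C)=O)[C@@H]3C)[C@](C)(C#C[Si](C)(C)C)[C@@H]2C1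
F8 | step 36 | seco triene ethyl ester (C1 ethyl ester, free 23-OH) | CO[C@@H]1C[C@H](O[Si](C)(C)C(C)(C)C)[C@@H]2C=C[C@H](/C=C(C)/C=C/[C@@H](C)[C@@H](O)[C@H](C)[C@@H]3OC(C)(C)N(C(C)=O)[C@@H]3C)[C@](C)(/C=C/C(C)=C\C=C\C(=O)OCC)[C@@H]2C1
F9 | step 36 | seco trienoic acid (C1 acid, free 23-OH) | CO[C@@H]1C[C@H](O[Si](C)(C)C(C)(C)C)[C@@H]2C=C[C@H](/C=C(C)/C=C/[C@@H](C)[C@@H](O)[C@H](C)[C@@H]3OC(C)(C)N(C(C)=O)[C@@H]3C)[C@](C)(/C=C/C(C)=C\C=C\C(=O)O)[C@@H]2C1
A1 | alternative 1 | macrocyclic 18-en-20-yne (13-OTES, 25-OTBS) | CO[C@@H]1C[C@H](O[Si](CC)(CC)CC)[C@@H]2C=C[C@@H]3/C=C(C)/C#C[C@@H](C)[C@H]([C@H](C)[C@H](O[Si](C)(C)C(C)(C)C)[C@@H](C)NC(C)=O)OC(=O)/C=C/C=C(C)\C=C\[C@]3(C)[C@@H]2C1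
A2 | alternative 2 | cis-decalin C11 ketone (13-OPMB, C8 and C17 silyloxymethyl arms) | O=C1C[C@H](OCc3ccc(OC)cc3)[C@@H]2C=C[C@H](CO[Si](C)(C)C(C)(C)C)[C@](C)(CO[Si](C(C)C)(C(C)C)C(C)C)[C@@H]2C1
A3 | alternative 3 | cis-decalin with C8 vinyl group (11-OMe, 13-OTBS, C17 silyloxymethyl) | CO[C@@H]1C[C@H](O[Si](C)(C)C(C)(C)C)[C@@H]2C=C[C@H](CO[Si](C)(C)C(C)(C)C)[C@](C)(C=C)[C@@H]2C1
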